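## Analysis of the target

The target 24 is a 2,3-dimethylchroman-4-one whose benzene ring (ring A: C4a, C5, C6, C7, C8, C8a) is substituted on every carbon. It carries the chelated 5-OH, the (3R)-hexanoic acid chain bound through C3' to C6, a methoxy group on C7 and a prenyl group on C8; the dihydropyranone (ring B: O1, C2, C3, C4) is fused across C4a–C8a. There are three stereocentres. C2 (S) and C3 (S) carry trans methyl groups; the benzylic C3' (R) is separated from them by the arene, so the two sets cannot control each other and are best made in separate enantiopure fragments. C3 is α to the C4 ketone and can epimerize, base can open the O1–C2 bond by retro-oxa-Michael reaction (which would erase C2 as well), the prenyl alkene does not tolerate strong acid or hydrogenation, and the acid can lactonize onto the 5-OH. The hard part is the hexasubstituted arene: placing a branched, stereodefined alkyl group on C6 between two oxygenated carbons, and a prenyl group on C8, by substitution on a crowded ring whose oxygen donors are tied up by the C4 acyl group is unattractive. Ring A, however, has oxygen on C5, C7 and C8a and the acyl carbon C4 on C4a: it is an acylphloroglucinol, that is a tetraketide chain C4–C4a–C8a–C8–C7–C6–C5 folded so that C4a is bonded to C5. Because the C8a oxygen is already the ring oxygen O1, ring B can be made first and serve as a mask for one chain carbonyl, and ring A can then be closed by forming C4a–C5 with C6 and C8 already substituted.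

## Retrosynthetic reasoning

**24 to 22 (ester C–O bond).** The acid is unveiled last. A tert-butyl ester is carried because it must survive alkoxide in the ring-forming step without transesterification and, above all, without being attacked by the C8 carbanion in a six-membered Dieckmann-type closure (C8–C7–C6–C3'–C2'–C1'). It is removed by silyl transfer under buffered conditions, so that the prenyl alkene and the 5-OH/acid pair never meet a strong protic acid.

**22 to 21 (O7–CH3).** O7 is a ketone oxygen until ring A exists, so the methyl group can only be added afterwards. The forward reaction must tell two phenols apart: the 5-OH is held in a hydrogen bond to C4=O, whereas the 7-OH is the free, more acidic phenol para to that carbonyl.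

**21 to 20 (C4a–C5, ring A).** This is the strategic cut. Opening C4a–C5 turns the arene into a chain in which C5 is an ester carbon, C7 a ketone and C8a the enol-ether carbon of ring B. The cut is made here and not at C6–C7 or C8–C8a because C4a is the only ring A carbon that is nucleophilic as part of the vinylogous ester, and C5 the only one that can be an acyl electrophile with a leaving group. What is gained is that both crowded substituents, at C6 and at C8, are placed by enolate chemistry on an open chain. The forward reaction must make the dienolate of ring B attack the ester through C4a and then aromatize.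

**20 to 18 and 19 (C8–prenyl).** The prenyl group is put on last, after the hindered C6–C7 bond has been made with an unbranched acyl partner. C8 in 18 is flanked by the C7 ketone and the vinylogous ester, so a doubly deprotonated 18 should take up the allylic bromide 19 there and not at the tertiary C6.

**18 to 9 and 15 (C6–C7).** The β-keto ester is cut between the ketone carbon and the ester-bearing carbon. C7 comes from the carboxyl carbon of acid 9 (activated as imidazolide 16), C6 from the malonate carbon of half-ester 15, whose free carboxyl group is lost in a decarboxylative Claisen condensation. This pairing is chosen because 9 carries an acidic CH2: a strongly basic ester enolate would only deprotonate it, whereas the magnesium-chelated enolate of a malonic half-ester is formed with a tertiary amine and is matched to such an acyl donor.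

**9 through 8 to 6 (O1–C8a and the C4a=C8a double bond, ring B).** Ring B is closed by cyclodehydration of a δ-hydroxy-β-diketone while the chain holds only two ketones. If the ring were closed after the full chain had been assembled, the free 1,3,5-tricarbonyl array could equally close to a γ-pyrone or fold by aldol condensation. Closing ring B early also keeps O1 and C2 connected from then on.

**6 to 4 and 5 (C4–C4a).** The diketo ester is cut next to the carbonyl that becomes C4. The terminal carbanion of the dianion of 5 is acylated by the Weinreb amide 4, which stops at the tetrahedral stage and so avoids proton transfer from the product.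

**4 through 3 and 2 to 1 (C3–CH3).** The C2/C3 pair is taken from the chiral pool. The carbinol centre of 1 becomes C2, and the C3 methyl group is introduced anti to it by alkylation of the chelated alkoxide enolate.

**15 through 14, 13 and 12 to 10 and 11 (C6–C3').** The benzylic centre is made as the β-carbon of an enal. Malonate 11 adds to 10 under amine catalysis, which sets C3' and at the same time supplies C6 and C5 as the malonate carbon and one of its esters. The aldehyde becomes the tert-butyl ester, and one methyl ester is hydrolysed to give the half-ester needed for the decarboxylative Claisen step.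

## Alternatives that were turned down

**Alternative 1:** The disconnection is C6–C3' on the finished chromanone. In the forward step (2S,3S)-5-hydroxy-7-methoxy-2,3-dimethyl-8-(3-methylbut-2-en-1-yl)chroman-4-one A1 would add through C6 to the β-carbon of the iminium ion formed from 10 and a diarylprolinol silyl ether; the freed aldehyde would be trapped by the 5-OH as the six-membered lactol A2, which would later be oxidized and opened to the acid.
- For it: it is the shortest conceivable route, the catalyst sets C3' in the very step that makes the hardest bond, and it uses the same aldehyde 10.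
- Against it: C6 of A1 lies between two oxygen substituents whose donor power is drained by the C4 carbonyl (the 5-OH is chelated, O7 is a vinylogous ester oxygen), and the reaction would create a hexasubstituted arene bearing a secondary alkyl group. Iminium Friedel–Crafts alkylations of phenols rely on unhindered, strongly electron-rich partners. A1 must also first be made as a single trans isomer, which this step does not address, and the lactol must finally be opened against the tendency of the acid to close again onto O5.
- Comparison: Alternative 1 is stronger in step economy and convergence. The chosen route offers instead a ring closure that never has to form a bond to a crowded arene carbon.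

**Alternative 2:** The disconnection is C3–C4, with ring B closed last. In the forward step methyl (3R)-3-{4-[(2S)-but-3-en-2-yloxy]-3-formyl-2,6-dimethoxy-5-(3-methylbut-2-en-1-yl)phenyl}hexanoate A3 would be converted by a chiral triazolium-derived carbene into its Breslow intermediate, which adds across the terminal alkene to give the chromanone A4.
- For it: C2 comes from an inexpensive allylic alcohol, C3 can settle to the trans arrangement, and ring B is not exposed to the base-promoted chain chemistry.
- Against it: the central problem is left untouched, because the hexasubstituted ring A of A3, with the C6 side chain and the C8 prenyl group, must still be built by stepwise substitution of an arene. The aldehyde of A3 is flanked by two ortho alkoxy groups and the alkene sits on a branched ether, both of which slow the formation and the addition of the Breslow intermediate. A4 carries methyl ethers on both O5 and O7, so a selective 5-O-demethylation in the presence of the prenyl group and an ester hydrolysis follow.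
- Comparison: Alternative 2 is stronger in that it keeps the O1–C2 bond out of basic enolate steps. The chosen route offers instead the construction of ring A with all substituents already in place and needs only one O-methylation.

**Alternative 3:** The disconnection cuts four bonds of ring A. Irradiation of (2S,3S)-6-(2-diazo-5-methylhex-4-enoyl)-2,3-dimethyl-2,3-dihydro-4H-pyran-4-one A5 would give a vinylketene by Wolff rearrangement; addition of the ynol ether methyl (3R)-3-(methoxyethynyl)hexanoate A6, opening of the cyclobutenone and 6π closure would give the methyl ester A7 of the target.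
- For it: it is the most convergent plan, the polarity of the ynol ether fixes the regiochemistry, and the 5-OH and the 7-OMe arise already differentiated; on this last point it is stronger than the chosen route, which needs a selective methylation.
- Against it: A5 is an α-alkyl diazo ketone in which a 1,2-hydrogen shift of the carbene competes with the Wolff shift, its enone chromophore and its prenyl alkene are exposed to light and to the ketene, and A6 is a sensitive ynol ether next to a stereocentre. Both partners need several steps through fragile intermediates, and the thermal cyclobutenone opening heats a ring that can open by retro-oxa-Michael reaction.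
- Comparison: Alternative 3 is stronger in convergence and oxygen differentiation. The chosen route offers instead robust enolate chemistry from cheap chiral building blocks, no diazo compound or photochemistry, and a risky step that has a close fallback from the same fragments.

Key step: step 13

Assumption: the (S)-configured diarylprolinol silyl ether of step 7 is taken to follow the usual shielding model (attack on the face of the (E)-iminium ion opposite the diarylsilyloxymethyl group), which for this aliphatic enal corresponds to the (3R) adduct 12.

## Route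

Step 1
Reactants: 1 ethyl (3S)-3-hydroxybutanoate
Product: 2 ethyl (2S,3S)-3-hydroxy-2-methylbutanoate
Conditions: LiN(iPr)2 (2.2 equiv), THF, −50 to −20 °C; MeI, DMPU, −78 to 0 °C; AcOH
Reagents that add atoms: iodomethane, CI
Why: Fráter–Seebach alkylation: double deprotonation gives a chelated lithium alkoxide enolate whose six-membered chelate exposes the face anti to the C3 methyl group, so iodomethane should enter anti to the oxygen-bearing centre and set C2 as S. The carbinol centre of 1 controls the new centre and is itself untouched.

Step 2
Reactants: 2 ethyl (2S,3S)-3-hydroxy-2-methylbutanoate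
Product: 3 ethyl (2S,3S)-3-[(tert-butyldimethylsilyl)oxy]-2-methylbutanoate
Conditions: t-BuMe2SiCl, imidazole, DMF, rt
Reagents that add atoms: tert-butyl(chloro)dimethylsilane, CC(C)(C)[Si](C)(C)Cl
Why: Standard silylation of a secondary alcohol; the silyl ether prevents alkoxide formation and retro-aldol cleavage in the next two basic steps.

Step 3
Reactants: 3 ethyl (2S,3S)-3-[(tert-butyldimethylsilyl)oxy]-2-methylbutanoate
Product: 4 (2S,3S)-3-[(tert-butyldimethylsilyl)oxy]-N-methoxy-N,2-dimethylbutanamide
Conditions: MeNH(OMe)·HCl, i-PrMgCl, THF, −20 to 0 °C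
Reagents that add atoms: N,O-dimethylhydroxylamine hydrochloride, CNOC.Cl
Why: Weinreb amide formation by aminolysis of the ester with the chloromagnesium amide of N,O-dimethylhydroxylamine; at or below 0 °C acylation should be faster than enolization, so C2 keeps its configuration.

Step 4
Reactants: 4 (2S,3S)-3-[(tert-butyldimethylsilyl)oxy]-N-methoxy-N,2-dimethylbutanamide; 5 tert-butyl 3-oxobutanoate
Product: 6 tert-butyl (6S,7S)-7-[(tert-butyldimethylsilyl)oxy]-6-methyl-3,5-dioxooctanoate
Conditions: 5 (2 equiv), NaH, THF, 0 °C; n-BuLi, −10 °C; then 4, −78 to −30 °C; AcOH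
Reagents that add atoms: none
Why: γ-Acylation of a β-keto ester dianion (Claisen-type): the terminal carbanion of the dianion of 5 adds to the Weinreb amide, and the chelated tetrahedral adduct survives until the quench, so neither over-addition nor proton transfer from the product to unreacted dianion can occur. The α-centre of 4 meets base only at low temperature.

Step 5
Reactants: 6 tert-butyl (6S,7S)-7-[(tert-butyldimethylsilyl)oxy]-6-methyl-3,5-dioxooctanoate
Product: 8 tert-butyl 2-[(2S,3S)-2,3-dimethyl-4-oxo-3,4-dihydro-2H-pyran-6-yl]acetate, via hydroxy diketo ester 7 (not isolated)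
Conditions: 48% aq. HF, MeCN, 0 °C to rt; then p-TsOH·H2O (cat.), CH2Cl2, rt
Reagents that add atoms: none
Why: Cyclodehydration of a δ-hydroxy-β-diketone: acidic desilylation frees the C7 hydroxyl, which adds to the C3 ketone in a six-membered hemiketal, and acid-catalysed loss of water gives the conjugated vinylogous ester. No bond to a stereocentre is broken, the trans (diequatorial) arrangement is also the thermodynamic one, and the tert-butyl ester tolerates both acids.

Step 6
Reactants: 8 tert-butyl 2-[(2S,3S)-2,3-dimethyl-4-oxo-3,4-dihydro-2H-pyran-6-yl]acetate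
Product: 9 2-[(2S,3S)-2,3-dimethyl-4-oxo-3,4-dihydro-2H-pyran-6-yl]acetic acid
Conditions: CF3CO2H/CH2Cl2 1:3, 0 °C; evaporation below 25 °C, used crude
Reagents that add atoms: none
Why: Acidolysis of the tert-butyl ester with loss of isobutene; the vinylogous ester is stable to anhydrous acid. The vinylogous β-keto acid 9 is kept cold and used at once because it can decarboxylate on warming.

Step 7
Reactants: 10 (E)-hex-2-enal; 11 dimethyl propanedioate
Product: 12 dimethyl 2-[(3R)-1-oxohexan-3-yl]propanedioate
Conditions: (S)-2-{bis[3,5-bis(trifluoromethyl)phenyl](trimethylsilyloxy)methyl}pyrrolidine (10 mol %), 11 (1.5 equiv), EtOH, 0 °C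
Reagents that add atoms: none
Why: Iminium-ion organocatalytic Michael addition: the (E)-iminium ion of 10 is shielded on one face by the diarylsilyloxymethyl group and the malonate adds to the open face of the β-carbon, which sets C3' as R.

Step 8
Reactants: 12 dimethyl 2-[(3R)-1-oxohexan-3-yl]propanedioate
Product: 13 (3R)-3-(1,3-dimethoxy-1,3-dioxopropan-2-yl)hexanoic acid
Conditions: NaClO2, NaH2PO4, 2-methylbut-2-ene, t-BuOH/H2O, 0 °C to rt
Reagents that add atoms: sodium chlorite, [Na+].[O-]Cl=O
Why: Pinnick oxidation: chlorite oxidizes only the aldehyde, and the alkene scavenger removes hypochlorous acid before it can chlorinate the malonate C–H. The stereocentre is β to the aldehyde and cannot epimerize.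

Step 9
Reactants: 13 (3R)-3-(1,3-dimethoxy-1,3-dioxopropan-2-yl)hexanoic acid
Product: 14 dimethyl 2-[(3R)-1-(tert-butoxy)-1-oxohexan-3-yl]propanedioate
Conditions: Cl3CC(=NH)Ot-Bu (2 equiv), BF3·OEt2 (cat.), CH2Cl2/cyclohexane, rt
Reagents that add atoms: tert-butyl 2,2,2-trichloroacetimidate, CC(C)(C)OC(=N)C(Cl)(Cl)Cl
Why: Acid-catalysed tert-butylation of a carboxylic acid with a trichloroacetimidate; no base is present, so the malonate is left alone.

Step 10
Reactants: 14 dimethyl 2-[(3R)-1-(tert-butoxy)-1-oxohexan-3-yl]propanedioate
Product: 15 (3R)-5-(tert-butoxy)-2-(methoxycarbonyl)-5-oxo-3-propylpentanoic acid (both C2 epimers)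
Conditions: KOH (1.0 equiv), MeOH/H2O, 0 °C; cold 1 M HCl to pH 3
Reagents that add atoms: potassium hydroxide, [K+].[OH-]
Why: Selective monosaponification of a malonic diester: once one ester is hydrolysed, the carboxylate retards attack on the second, and the tert-butyl ester is inert to cold hydroxide. The new centre at the malonate carbon is of no consequence because it becomes the enolizable C6.

Step 11
Reactants: 9 2-[(2S,3S)-2,3-dimethyl-4-oxo-3,4-dihydro-2H-pyran-6-yl]acetic acid; 15 (3R)-5-(tert-butoxy)-2-(methoxycarbonyl)-5-oxo-3-propylpentanoic acid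
Product: 18 5-tert-butyl 1-methyl (3R)-2-{2-[(2S,3S)-2,3-dimethyl-4-oxo-3,4-dihydro-2H-pyran-6-yl]acetyl}-3-propylpentanedioate (C2 epimers and enol), via acyl imidazolide 16 (not isolated), via acylmalonic half-acid 17 (not isolated)
Conditions: 9, CDI, THF, 0 °C to rt; then 15 (1.3 equiv), MgCl2, Et3N, THF/MeCN, rt; aq. citric acid
Reagents that add atoms: none
Why: Masamune–Brooks-type decarboxylative Claisen condensation: imidazolide 16 acylates the magnesium enolate of half-ester 15 at carbon, and the acylmalonic half-acid 17 loses CO2 on acidification to leave the α-substituted β-keto ester. The nucleophile is formed with a tertiary amine under magnesium chelation, which suits an acyl donor that itself has an acidic CH2; C3' is not enolizable and is carried through.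

Step 12
Reactants: 18 5-tert-butyl 1-methyl (3R)-2-{2-[(2S,3S)-2,3-dimethyl-4-oxo-3,4-dihydro-2H-pyran-6-yl]acetyl}-3-propylpentanedioate; 19 1-bromo-3-methylbut-2-ene
Product: 20 5-tert-butyl 1-methyl (3R)-2-{2-[(2S,3S)-2,3-dimethyl-4-oxo-3,4-dihydro-2H-pyran-6-yl]-5-methylhex-4-enoyl}-3-propylpentanedioate (mixture at the two enolizable chain carbons)
Conditions: LiN(iPr)2 (2.1 equiv), THF, −78 °C; 19 (1.05 equiv), −78 to −20 °C; AcOH
Reagents that add atoms: none
Why: γ-Alkylation of a β-keto ester dianion: two equivalents of amide base remove the C6 and C8 protons, and the allylic bromide should be taken up at C8, a secondary carbon that is α to the C7 carbonyl and the γ-terminus of the vinylogous ester, whereas C6 is tertiary and screened by the branched C3'. The configuration at C8 is left uncontrolled because C8 becomes an arene carbon in step 13.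

Step 13
Reactants: 20 5-tert-butyl 1-methyl (3R)-2-{2-[(2S,3S)-2,3-dimethyl-4-oxo-3,4-dihydro-2H-pyran-6-yl]-5-methylhex-4-enoyl}-3-propylpentanedioate
Product: 21 tert-butyl (3R)-3-[(2S,3S)-5,7-dihydroxy-2,3-dimethyl-8-(3-methylbut-2-en-1-yl)-4-oxo-3,4-dihydro-2H-chromen-6-yl]hexanoate
Conditions: Mg(OMe)2 (6 equiv), MeOH, rt to 65 °C; cold 0.5 M HCl
Reagents that add atoms: none
Why: Magnesium methoxide removes the C6 proton of the β-keto ester and then the C8 proton, the latter giving a dienolate that runs through C8a=C4a to the C4 oxygen; its C4a terminus adds to the magnesium-chelated ester carbonyl C5, methoxide leaves, and enolization of the C5 and C7 carbonyls aromatizes ring A as its magnesium phenoxide. The closest known reaction type is the biomimetic Claisen cyclization of 3,5,7-trioxoalkanoates and pyranone-masked relatives to acylphloroglucinols with the same base; a chain substituted at both C6 and C8 is an untested substrate of that reaction. Ring A closes in the 6-(enolexo)-exo-trig mode. No stereocentre is formed: C3' is not enolizable, C3 is not acidic while C4 is an enolate oxygen, and afterwards the trans arrangement is the thermodynamically preferred one. The step needs C-acylation at C4a to win over every other closure, and the substrate secures this: aldol attack of C6 on C4 would give a bridged ring with a bridgehead alkene that cannot aromatize, attack of C8 on the side-chain ester is blocked by the tert-butyl group, and lactonization to a 2-pyranone is impossible because the C8a oxygen is tied up as O1. Cleavage of the C7 ketone by methoxide is disfavoured because C7 lies between two enolized carbons, and the irreversible aromatization pulls the equilibria forward.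

Step 14
Reactants: 21 tert-butyl (3R)-3-[(2S,3S)-5,7-dihydroxy-2,3-dimethyl-8-(3-methylbut-2-en-1-yl)-4-oxo-3,4-dihydro-2H-chromen-6-yl]hexanoate
Product: 22 tert-butyl (3R)-3-[(2S,3S)-5-hydroxy-7-methoxy-2,3-dimethyl-8-(3-methylbut-2-en-1-yl)-4-oxo-3,4-dihydro-2H-chromen-6-yl]hexanoate
Conditions: MeI (1.2 equiv), K2CO3 (1.5 equiv), acetone, rt
Reagents that add atoms: iodomethane, CI
Why: Williamson methylation of the more acidic phenol: the 7-OH is free and para to the C4 carbonyl, the 5-OH is held in a six-membered hydrogen bond to C4=O, so one equivalent of iodomethane with a carbonate base should alkylate O7 only. The weak base and room temperature are chosen to leave C3 and the O1–C2 bond alone.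

Step 15
Reactants: 22 tert-butyl (3R)-3-[(2S,3S)-5-hydroxy-7-methoxy-2,3-dimethyl-8-(3-methylbut-2-en-1-yl)-4-oxo-3,4-dihydro-2H-chromen-6-yl]hexanoate
Product: 24 (3R)-3-[(2S,3S)-5-hydroxy-7-methoxy-2,3-dimethyl-8-(3-methylbut-2-en-1-yl)-4-oxo-3,4-dihydro-2H-chromen-6-yl]hexanoic acid, via bis(trimethylsilyl) derivative 23 (not isolated)
Conditions: Me3SiOTf, 2,6-lutidine, CH2Cl2, 0 °C; then H2O/MeOH, rt
Reagents that add atoms: none
Why: Silyl-triflate-mediated cleavage of a tert-butyl ester: O-silylation of the ester carbonyl triggers loss of isobutene to the silyl ester, the hindered pyridine buffers the triflic acid so that the prenyl alkene is not protonated, and aqueous methanol hydrolyses the silyl ester and the aryl silyl ether. No stereocentre takes part.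

## Compound list

1 | ethyl (3S)-3-hydroxybutanoate | C[C@H](O)CC(=O)OCC | starting material
2 | ethyl (2S,3S)-3-hydroxy-2-methylbutanoate | CCOC(=O)[C@@H](C)[C@H](C)O | intermediate
3 | ethyl (2S,3S)-3-[(tert-butyldimethylsilyl)oxy]-2-methylbutanoate | CCOC(=O)[C@@H](C)[C@H](C)O[Si](C)(C)C(C)(C)C | intermediate
4 | (2S,3S)-3-[(tert-butyldimethylsilyl)oxy]-N-methoxy-N,2-dimethylbutanamide | CON(C)C(=O)[C@@H](C)[C@H](C)O[Si](C)(C)C(C)(C)C | intermediate
5 | tert-butyl 3-oxobutanoate | CC(=O)CC(=O)OC(C)(C)C | starting material
6 | tert-butyl (6S,7S)-7-[(tert-butyldimethylsilyl)oxy]-6-methyl-3,5-dioxooctanoate | CC(C)(C)OC(=O)CC(=O)CC(=O)[C@@H](C)[C@H](C)O[Si](C)(C)C(C)(C)C | intermediate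
7 | tert-butyl (6S,7S)-7-hydroxy-6-methyl-3,5-dioxooctanoate (formed in the flask in step 5, in equilibrium with its cyclic hemiketal) | CC(C)(C)OC(=O)CC(=O)CC(=O)[C@@H](C)[C@H](C)O | intermediate
8 | tert-butyl 2-[(2S,3S)-2,3-dimethyl-4-oxo-3,4-dihydro-2H-pyran-6-yl]acetate | CC(C)(C)OC(=O)CC1=CC(=O)[C@@H](C)[C@H](C)O1 | intermediate
9 | 2-[(2S,3S)-2,3-dimethyl-4-oxo-3,4-dihydro-2H-pyran-6-yl]acetic acid | OC(=O)CC1=CC(=O)[C@@H](C)[C@H](C)O1 | intermediate
10 | (E)-hex-2-enal | CCC/C=C/C=O | starting material
11 | dimethyl propanedioate (dimethyl malonate) | COC(=O)CC(=O)OC | starting material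
12 | dimethyl 2-[(3R)-1-oxohexan-3-yl]propanedioate | CCC[C@H](CC=O)C(C(=O)OC)C(=O)OC | intermediate
13 | (3R)-3-(1,3-dimethoxy-1,3-dioxopropan-2-yl)hexanoic acid | CCC[C@H](CC(=O)O)C(C(=O)OC)C(=O)OC | intermediate
14 | dimethyl 2-[(3R)-1-(tert-butoxy)-1-oxohexan-3-yl]propanedioate | CCC[C@H](CC(=O)OC(C)(C)C)C(C(=O)OC)C(=O)OC | intermediate
15 | (3R)-5-(tert-butoxy)-2-(methoxycarbonyl)-5-oxo-3-propylpentanoic acid (both C2 epimers) | CCC[C@H](CC(=O)OC(C)(C)C)C(C(=O)O)C(=O)OC | intermediate
16 | 1-{2-[(2S,3S)-2,3-dimethyl-4-oxo-3,4-dihydro-2H-pyran-6-yl]acetyl}-1H-imidazole (formed in the flask in step 11) | O=C(CC1=CC(=O)[C@@H](C)[C@H](C)O1)n1ccnc1 | intermediate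
17 | (3R)-5-(tert-butoxy)-2-{2-[(2S,3S)-2,3-dimethyl-4-oxo-3,4-dihydro-2H-pyran-6-yl]acetyl}-2-(methoxycarbonyl)-5-oxo-3-propylpentanoic acid (formed in the flask in step 11) | CCC[C@H](CC(=O)OC(C)(C)C)C(C(=O)O)(C(=O)OC)C(=O)CC1=CC(=O)[C@@H](C)[C@H](C)O1 | intermediate
18 | 5-tert-butyl 1-methyl (3R)-2-{2-[(2S,3S)-2,3-dimethyl-4-oxo-3,4-dihydro-2H-pyran-6-yl]acetyl}-3-propylpentanedioate | CCC[C@H](CC(=O)OC(C)(C)C)C(C(=O)OC)C(=O)CC1=CC(=O)[C@@H](C)[C@H](C)O1 | intermediate
19 | 1-bromo-3-methylbut-2-ene (prenyl bromide) | CC(C)=CCBr | starting material
20 | 5-tert-butyl 1-methyl (3R)-2-{2-[(2S,3S)-2,3-dimethyl-4-oxo-3,4-dihydro-2H-pyran-6-yl]-5-methylhex-4-enoyl}-3-propylpentanedioate | CCC[C@H](CC(=O)OC(C)(C)C)C(C(=O)OC)C(=O)C(CC=C(C)C)C1=CC(=O)[C@@H](C)[C@H](C)O1 | intermediate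
21 | tert-butyl (3R)-3-[(2S,3S)-5,7-dihydroxy-2,3-dimethyl-8-(3-methylbut-2-en-1-yl)-4-oxo-3,4-dihydro-2H-chromen-6-yl]hexanoate | CCC[C@H](CC(=O)OC(C)(C)C)c1c(O)c2c(c(CC=C(C)C)c1O)O[C@@H](C)[C@H](C)C2=O | intermediate
22 | tert-butyl (3R)-3-[(2S,3S)-5-hydroxy-7-methoxy-2,3-dimethyl-8-(3-methylbut-2-en-1-yl)-4-oxo-3,4-dihydro-2H-chromen-6-yl]hexanoate | CCC[C@H](CC(=O)OC(C)(C)C)c1c(O)c2c(c(CC=C(C)C)c1OC)O[C@@H](C)[C@H](C)C2=O | intermediate
23 | trimethylsilyl (3R)-3-[(2S,3S)-7-methoxy-2,3-dimethyl-8-(3-methylbut-2-en-1-yl)-4-oxo-5-(trimethylsilyloxy)-3,4-dihydro-2H-chromen-6-yl]hexanoate (formed in the flask in step 15) | CCC[C@H](CC(=O)O[Si](C)(C)C)c1c(O[Si](C)(C)C)c2c(c(CC=C(C)C)c1OC)O[C@@H](C)[C@H](C)C2=O | intermediate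
24 | (3R)-3-[(2S,3S)-5-hydroxy-7-methoxy-2,3-dimethyl-8-(3-methylbut-2-en-1-yl)-4-oxo-3,4-dihydro-2H-chromen-6-yl]hexanoic acid | CCC[C@H](CC(=O)O)c1c(O)c2c(c(CC=C(C)C)c1OC)O[C@@H](C)[C@H](C)C2=O | target

## Step count and least certain steps

Total: 15 steps. Longest linear sequence: 11 steps (steps 1–6 and 11–15, from 1 to 24); the side-chain branch (steps 7–10) joins at step 11.

**Step 13 (key step).** The ring closure may stall, because the planar dienolate has to hold substituents on both C6 and C8 close to each other. In that case slower processes take over: cleavage of the C7 ketone by methoxide, opening of ring B by methoxide at C8a (which would cost the C2/C3 configuration), or transfer of the side-chain ester to a methyl ester by way of a phenoxide.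
Fallback: the closure is run before the prenyl group is present. It sets out from 18, which under the same magnesium methoxide conditions should close more easily to tert-butyl (3R)-3-[(2S,3S)-5,7-dihydroxy-2,3-dimethyl-4-oxo-3,4-dihydro-2H-chromen-6-yl]hexanoate F1. C8 is then the only free ring carbon, and C-prenylation of the phloroglucinol-type phenoxide with 19 and DBU in THF comes back to the route at 21.

**Step 11.** Proton transfer from the acidic CH2 of 16 to the magnesium enolate, self-condensation of 16, and slow acylation of the branched half-ester may lead mainly to simple decarboxylation of 15.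
Fallback: the polarity is reversed, so that the acidic partner is the nucleophile. It sets out from 9 and 15. Acid 9 is esterified (allyl bromide, KHCO3, DMF) to prop-2-en-1-yl 2-[(2S,3S)-2,3-dimethyl-4-oxo-3,4-dihydro-2H-pyran-6-yl]acetate F2. Half-ester 15 is converted with 1-chloro-N,N,2-trimethylprop-1-en-1-amine into 5-tert-butyl 1-methyl (3R)-2-(carbonochloridoyl)-3-propylpentanedioate F3. The magnesium enolate of F2 (MgCl2, Et3N) is C-acylated by F3 to give 5-tert-butyl 1-methyl (3R)-2-{2-[(2S,3S)-2,3-dimethyl-4-oxo-3,4-dihydro-2H-pyran-6-yl]-3-oxo-3-(prop-2-en-1-yloxy)propanoyl}-3-propylpentanedioate F4. Removal of the allyl group with Pd(PPh3)4 and morpholine, with loss of CO2, comes back to the route at 18.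

**Step 12.** Alkylation may go to the wrong position (C6, C4a or oxygen), or a second prenyl group may enter at C8.
Fallback: the prenyl group is introduced before the chain is joined, where only one acidic site exists. It sets out from 8, whose sodium enolate (NaH, THF) is alkylated by 19 to tert-butyl 2-[(2S,3S)-2,3-dimethyl-4-oxo-3,4-dihydro-2H-pyran-6-yl]-5-methylhex-4-enoate F5. Cleavage of the ester with Me3SiOTf and 2,6-lutidine gives 2-[(2S,3S)-2,3-dimethyl-4-oxo-3,4-dihydro-2H-pyran-6-yl]-5-methylhex-4-enoic acid F6. Decarboxylative Claisen condensation of its imidazolide with 15 (MgCl2, Et3N) comes back to the route at 20.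

**Step 7.** Aliphatic enals are slower and less selective partners in iminium catalysis, so incomplete conversion and erosion of the enantiomeric purity by an uncatalysed or reversible addition are possible.
Fallback: the stereocentre is set on a nitroalkene instead. It sets out from 11, which adds to (E)-1-nitropent-1-ene F7 under a bifunctional tertiary amine–thiourea catalyst of the appropriate configuration to give dimethyl 2-[(2S)-1-nitropentan-2-yl]propanedioate F8. A Nef reaction (NaOMe, MeOH; then buffered aqueous TiCl3) comes back to the route at 12.

**Step 14.** Carbonate base may open ring B by retro-oxa-Michael reaction (loss of C2 and C3), a second methylation may occur at O5, or a phenoxide may attack the side-chain ester.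
Fallback: methylation without base by a Mitsunobu reaction (MeOH, PPh3, diisopropyl azodicarboxylate), in which the more acidic 7-OH is the pronucleophile. It sets out from 21 and comes back at 22 without a new intermediate.

## Further compounds

F1 | step 13 | tert-butyl (3R)-3-[(2S,3S)-5,7-dihydroxy-2,3-dimethyl-4-oxo-3,4-dihydro-2H-chromen-6-yl]hexanoate | CCC[C@H](CC(=O)OC(C)(C)C)c1c(O)c2c(cc1O)O[C@@H](C)[C@H](C)C2=O
F2 | step 11 | prop-2-en-1-yl 2-[(2S,3S)-2,3-dimethyl-4-oxo-3,4-dihydro-2H-pyran-6-yl]acetate | C=CCOC(=O)CC1=CC(=O)[C@@H](C)[C@H](C)O1
F3 | step 11 | 5-tert-butyl 1-methyl (3R)-2-(carbonochloridoyl)-3-propylpentanedioate | CCC[C@H](CC(=O)OC(C)(C)C)C(C(=O)Cl)C(=O)OC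
F4 | step 11 | 5-tert-butyl 1-methyl (3R)-2-{2-[(2S,3S)-2,3-dimethyl-4-oxo-3,4-dihydro-2H-pyran-6-yl]-3-oxo-3-(prop-2-en-1-yloxy)propanoyl}-3-propylpentanedioate | CCC[C@H](CC(=O)OC(C)(C)C)C(C(=O)OC)C(=O)C(C(=O)OCC=C)C1=CC(=O)[C@@H](C)[C@H](C)O1
F5 | step 12 | tert-butyl 2-[(2S,3S)-2,3-dimethyl-4-oxo-3,4-dihydro-2H-pyran-6-yl]-5-methylhex-4-enoate | CC(C)=CCC(C(=O)OC(C)(C)C)C1=CC(=O)[C@@H](C)[C@H](C)O1
F6 | step 12 | 2-[(2S,3S)-2,3-dimethyl-4-oxo-3,4-dihydro-2H-pyran-6-yl]-5-methylhex-4-enoic acid | CC(C)=CCC(C(=O)O)C1=CC(=O)[C@@H](C)[C@H](C)O1
F7 | step 7 | (E)-1-nitropent-1-ene | CCC/C=C/[N+](=O)[O-]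
F8 | step 7 | dimethyl 2-[(2S)-1-nitropentan-2-yl]propanedioate | CCC[C@H](C[N+](=O)[O-])C(C(=O)OC)C(=O)OC
F0 | step 14 | none | none
A1 | alternative 1 | (2S,3S)-5-hydroxy-7-methoxy-2,3-dimethyl-8-(3-methylbut-2-en-1-yl)-2,3-dihydro-4H-chromen-4-one | COc1cc(O)c2c(c1CC=C(C)C)O[C@@H](C)[C@H](C)C2=O
A2 | alternative 1 | lactol in which a (4R)-2-hydroxy-4-propyl-3,4-dihydro-2H-pyran ring is fused through O5 and C6 to (2S,3S)-7-methoxy-2,3-dimethyl-8-(3-methylbut-2-en-1-yl)chroman-4-one, both epimers at the lactol carbon | CCC[C@@H]1CC(O)Oc2c1c(OC)c(CC=C(C)C)c1c2C(=O)[C@@H](C)[C@H](C)O1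
A3 | alternative 2 | methyl (3R)-3-{4-[(2S)-but-3-en-2-yloxy]-3-formyl-2,6-dimethoxy-5-(3-methylbut-2-en-1-yl)phenyl}hexanoate | CCC[C@H](CC(=O)OC)c1c(OC)c(C=O)c(O[C@@H](C)C=C)c(CC=C(C)C)c1OC
A4 | alternative 2 | methyl (3R)-3-[(2S,3S)-5,7-dimethoxy-2,3-dimethyl-8-(3-methylbut-2-en-1-yl)-4-oxo-3,4-dihydro-2H-chromen-6-yl]hexanoate | CCC[C@H](CC(=O)OC)c1c(OC)c2c(c(CC=C(C)C)c1OC)O[C@@H](C)[C@H](C)C2=O
A5 | alternative 3 | (2S,3S)-6-(2-diazo-5-methylhex-4-enoyl)-2,3-dimethyl-2,3-dihydro-4H-pyran-4-one | CC(C)=CCC(=[N+]=[N-])C(=O)C1=CC(=O)[C@@H](C)[C@H](C)O1
A6 | alternative 3 | methyl (3R)-3-(methoxyethynyl)hexanoate | CCC[C@H](CC(=O)OC)C#COC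
A7 | alternative 3 | methyl (3R)-3-[(2S,3S)-5-hydroxy-7-methoxy-2,3-dimethyl-8-(3-methylbut-2-en-1-yl)-4-oxo-3,4-dihydro-2H-chromen-6-yl]hexanoate | CCC[C@H](CC(=O)OC)c1c(O)c2c(c(CC=C(C)C)c1OC)O[C@@H](C)[C@H](C)C2=O
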